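The data stem from a simulated flask on assumed constants, noise included.

The vessel was closed, stirred and held at constant volume and temperature, and the earlier runs followed the ring Z forming from the substrate J.

| setting | Saturday's | Monday's | Thursday's | beta | eta | gamma |
|---|---|---|---|---|---|---|
| J | 0.062 M | 0.095 M | 0.24 M | 0.050 M | 0.10 M | 0.20 M |
| remark | run made earlier | run made earlier | run made earlier |  |  |  |
| time |  |  |  | 5.0 h | 5.0 h | 5.0 h |

- Saturday's (time / h: Z / %): 1.00: 9.9; 2.00: 17.5; 3.00: 21.8; 4.00: 26.0; 5.00: 29.1
- Monday's (time / h: Z / %): 0.417: 4.8; 0.833: 8.6; 1.33: 11.2; 2.50: 18.8; 5.00: 27.9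
- Thursday's (time / h: Z / %): 1.00: 8.0; 2.00: 14.5; 3.00: 17.8; 4.00: 19.6; 5.00: 22.0

(scatter of a reading: 0.5 percentage points)

- "hardly changes" means that all values lie within two and a half points (for a concentration: within two and a half percent of the largest)

* [Z] at the end for beta, eta, gamma, in this order
* the course of these numbers from the first flask to the last (hardly changes / rises all the way / falls, then rises / falls all the way / rises, then falls)

I wrote y for the yield of Z at 5.0 h as a fraction of the J charged, so that [Z] is y times the charge. In the runs y fell as the charge rose, from 29.1% on Saturday through 27.9% on Monday to 22.0% on Thursday.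

I began with a bracket for gamma, whose charge of 0.20 M lies between Monday's and Thursday's. Taking it that y kept falling with charge, Monday's yield gave a bound from above of 0.0558 M, and Thursday's gave a bound from below of 0.0440 M.

To tighten it, I replaced the curve by its mean slope. Monday to Thursday gave 0.407 L mol⁻¹ as the dilution slope s, the yield given up per unit of added charge. Saturday to Monday read 0.364 L mol⁻¹, so I saw no bend beyond a scatter of 0.5 percentage points per reading.

With s, I reckoned a yield of 23.6% for gamma. My row was 0.0148 M, 0.0277 M and 0.0473 M, rising.

The forecast, which is not my reckoning and differs slightly from it, gave 0.0148 M, 0.0275 M and 0.047 M, inside my bracket for gamma: “The yield falls, but absolute [Z] still rises all the way.”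

The flasks gave 0.0149 M, 0.0272 M and 0.0468 M, and the row rises all the way.

    J ⇌ E (K = 2.50, k = 0.150 h⁻¹)
    2 J ⇌ D (K = 20.0 L mol⁻¹, k = 0.980 L mol⁻¹ h⁻¹)
    Z ⇌ L (K = 2.20, k = 0.00760 h⁻¹)
    J → Z (k = 0.120 h⁻¹)

On these flasks, s puts beta 6.1 points above gamma in yield, and the results stand 6.4 points apart, a gap whose seat the [Z] numbers do not show: at the end D, each counted as two J, held 33.2% of the charge in gamma and 12.4% in beta. With the turning of 2 J into D, a second-order side reaction, taken away, the yields at the end were 33.3% in beta and 33.3% in gamma. That step is a part of the reason gamma stood at 0.0468 M at the end, acting together with the length of the run: a gamma run ten times as long gave 0.110 M.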